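Calyxin A is disconnected at heptanoid C2–C3, C3–C4 and, transiently, between one phloroglucinol oxygen and C5. The benzylic stereocentre C3 sits on the ring carbon flanked by two phenolic oxygens, so it can be the exocyclic carbon of an ortho-quinone methide. In one pot an aryl acetylide adds to a bis-Boc salicylaldehyde, Boc transfer and elimination release the alkynyl methide, and a chiral vinyl ether closes a chroman acetal by [4+2] cycloaddition, setting C3 and delivering C5 as a masked aldehyde. The precursors are 2,6-bis(Boc-oxy)-4-methoxybenzaldehyde, a lithium arylacetylide and trans-2-phenylcyclohexyl vinyl ether; C5, the E-styrene and the chalcone are added afterwards.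

Key step: step 8

Remarks
- Numbering: heptanoid carbons run from the styryl carbon bonded to its aryl group (C1) to the benzylic CH2 of the arylethyl end (C7). Ring intermediates use chroman numbering (chroman C4 = heptanoid C3, chroman C2 = heptanoid C5).
- Assumption: the (1R,2S)-auxiliary is taken to give the (4R)-chroman 15 as drawn; this sense of induction is not secured for an alkynyl methide, and the (1S,2R)-alcohol would replace 7, with nothing else changed, if the opposite face reacts.
- Remark: C6, C7 and their aryl group need a 2-arylethyl donor, so 4-(2-bromoethyl)phenol 20 is used; a 3-arylpropanoic acid would bring one carbon too many.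
- Remark: once both ring phenols carry the same group, the two free ring positions (each between OMe and an oxygen) are equivalent, so the chalcone carbonyl may enter at either.

Step 1
Reactants: 1 5-methoxyresorcinol
Product: 2 1-methoxy-3,5-bis(methoxymethoxy)benzene
Conditions: MOMCl (2.5 equiv), iPr2NEt (3 equiv), CH2Cl2, 0 °C → rt
Reagents that add atoms: chloromethyl methyl ether, COCCl
Why: Base-mediated O-alkylation of both phenols (Williamson-type etherification) installs the two acetal ethers that will direct the metalation.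

Step 2
Reactants: 2 1-methoxy-3,5-bis(methoxymethoxy)benzene
Product: 4 4-methoxy-2,6-bis(methoxymethoxy)benzaldehyde, via aryllithium 3 (not isolated)
Conditions: n-BuLi (1.1 equiv), THF, 0 °C → rt; then DMF, 0 °C; aq NH4Cl
Reagents that add atoms: N,N-dimethylformamide, CN(C)C=O
Why: Directed ortho-metalation, in which the two MOM ethers cooperatively steer n-BuLi to the carbon between them in preference to the positions next to the weaker methoxy director, followed by formylation of the aryllithium with DMF.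

Step 3
Reactants: 4 4-methoxy-2,6-bis(methoxymethoxy)benzaldehyde
Product: 5 2,6-dihydroxy-4-methoxybenzaldehyde
Conditions: HCl (cat.), MeOH, 50 °C; aqueous work-up
Reagents that add atoms: none
Why: Acid-catalysed acetal exchange with methanol removes both MOM groups as dimethoxymethane, so no free formaldehyde meets the electron-rich ring, and the hydrogen-bonded aldehyde is returned on aqueous work-up.

Step 4
Reactants: 5 2,6-dihydroxy-4-methoxybenzaldehyde
Product: 6 2,6-bis(tert-butoxycarbonyloxy)-4-methoxybenzaldehyde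
Conditions: Boc2O (2.3 equiv), DMAP (5 mol%), iPr2NEt (cat.), THF, 0 °C → rt
Reagents that add atoms: di-tert-butyl dicarbonate, CC(C)(C)OC(=O)OC(=O)OC(C)(C)C
Why: DMAP-catalysed O-acylation (carbonate formation) covers both phenols, and two identical carbonates make the later Boc transfer degenerate.

Step 5
Reactants: 7 (1R,2S)-trans-2-phenylcyclohexanol
Product: 8 (1R,2S)-1-(ethenyloxy)-2-phenylcyclohexane
Conditions: butyl vinyl ether (excess), Pd(OCOCF3)2 (1 mol%), 4,7-diphenyl-1,10-phenanthroline (1 mol%), Et3N (cat.), 75 °C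
Reagents that add atoms: butyl vinyl ether, C=COCCCC
Why: Palladium(II)-catalysed transfer vinylation (transetherification) converts the alcohol into its vinyl ether without touching the carbinol C–O bond, so both auxiliary stereocentres are retained.

Step 6
Reactants: 9 4-iodophenol
Product: 10 tert-butyl(4-iodophenoxy)dimethylsilane
Conditions: TBSCl, imidazole, DMF, rt
Reagents that add atoms: tert-butyldimethylsilyl chloride, CC(C)(C)[Si](C)(C)Cl
Why: Imidazole-promoted O-silylation of a phenol is routine and gives a group that survives organometallic reagents and leaves with fluoride at the end.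

Step 7
Reactants: 10 tert-butyl(4-iodophenoxy)dimethylsilane
Product: 11 tert-butyl(4-ethynylphenoxy)dimethylsilane
Conditions: HC≡CMgBr, ZnBr2, THF, 0 °C; then 10, Pd(PPh3)4 (3 mol%), rt
Reagents that add atoms: ethynylmagnesium bromide, C#C[Mg]Br
Why: Negishi cross-coupling of ethynylzinc bromide (made by transmetalation) with the aryl iodide gives the terminal alkyne directly, so no C-silyl group has to be removed next to the aryl silyl ether.

Step 8
Reactants: 6 2,6-bis(tert-butoxycarbonyloxy)-4-methoxybenzaldehyde; 11 tert-butyl(4-ethynylphenoxy)dimethylsilane; 8 (1R,2S)-1-(ethenyloxy)-2-phenylcyclohexane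
Product: 15 (2S,4R)-5-(tert-butoxycarbonyloxy)-4-{[4-(tert-butyldimethylsilyloxy)phenyl]ethynyl}-7-methoxy-2-{[(1R,2S)-2-phenylcyclohexyl]oxy}chroman (2,4-cis), via lithium acetylide 12 (not isolated), via benzylic carbonate phenoxide 13 (not isolated), via alkynyl ortho-quinone methide 14 (not isolated)
Conditions: 11, n-BuLi (1.0 equiv), THF, −78 °C; add to 6 and 8 (3 equiv), Et2O, −78 °C; then MgBr2·OEt2 (1.1 equiv), −78 °C → rt
Reagents that add atoms: none
Why: The acetylide adds to the aldehyde of 6, the alkoxide takes over a neighbouring Boc group (either one, since the two carbonates are equivalent) to give phenoxide 13, and magnesium-promoted 1,4-elimination of tert-butyl carbonate releases alkynyl ortho-quinone methide 14 at low temperature. The closest known reaction type is the organometal-triggered generation of ortho-quinone methides from O-Boc salicylaldehydes with inverse-electron-demand hetero-Diels–Alder trapping by enol ethers, used here with an alkynyl nucleophile in place of the usual alkyl, aryl or hydride. The pyran ring of the chroman is closed by an intermolecular [4+2] cycloaddition in which the O=C–C=C unit of the methide is the heterodiene and the vinyl ether the 2π partner, forming heptanoid C3–C4 and the aryl O–C5 bond and restoring the aromatic ring. The endo orientation of the alkoxy group sets the 2,4-cis relationship at the acetal carbon, and the face of the enol ether left open by the phenyl group of the (1R,2S)-auxiliary sets the absolute configuration at chroman C4 (heptanoid C3). The step needs the methide to be trapped by the enol ether and not by acetylide or tert-butoxide, which is secured by one equivalent of acetylide, by holding back elimination until the magnesium salt is added with excess enol ether present, and by the alkynyl substituent, which cannot undergo the oxa-6π closure open to a styryl methide.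

Step 9
Reactants: 15 (2S,4R)-5-(tert-butoxycarbonyloxy)-4-{[4-(tert-butyldimethylsilyloxy)phenyl]ethynyl}-7-methoxy-2-{[(1R,2S)-2-phenylcyclohexyl]oxy}chroman
Product: 17 (4R)-4-{[4-(tert-butyldimethylsilyloxy)phenyl]ethynyl}-7-methoxychroman-2,5-diol (anomeric mixture), via phenol acetal 16 (not isolated)
Conditions: piperidine (5 equiv), CH2Cl2, rt; evaporate; then 1 M HCl (aq), THF, rt → 40 °C
Reagents that add atoms: water, O
Why: Aminolysis of the aryl tert-butyl carbonate is followed by acid-catalysed hydrolysis of the mixed aryl alkyl acetal, which frees the recoverable auxiliary; C4 carries no leaving group and keeps its configuration, while the acetal centre is lost as intended.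

Step 10
Reactants: 17 (4R)-4-{[4-(tert-butyldimethylsilyloxy)phenyl]ethynyl}-7-methoxychroman-2,5-diol
Product: 18 (3R)-3-[2,6-bis(tert-butyldimethylsilyloxy)-4-methoxyphenyl]-5-[4-(tert-butyldimethylsilyloxy)phenyl]pent-4-ynal
Conditions: TBSCl (3 equiv), imidazole (6 equiv), DMAP (cat.), DMF, rt
Reagents that add atoms: tert-butyldimethylsilyl chloride, CC(C)(C)[Si](C)(C)Cl
Why: O-Silylation under ring–chain tautomerism, in which the hemiacetal equilibrates with the 2,6-dihydroxyaryl aldehyde and silylation of both phenols, the more acidic hydroxyls, should trap the open form as the free aldehyde.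

Step 11
Reactants: 18 (3R)-3-[2,6-bis(tert-butyldimethylsilyloxy)-4-methoxyphenyl]-5-[4-(tert-butyldimethylsilyloxy)phenyl]pent-4-ynal
Product: 19 (3R)-3-[2,6-bis(tert-butyldimethylsilyloxy)-3-iodo-4-methoxyphenyl]-5-[4-(tert-butyldimethylsilyloxy)phenyl]pent-4-ynal
Conditions: NIS (1.05 equiv), MeCN, 0 °C → rt, dark
Reagents that add atoms: N-iodosuccinimide, O=C1CCC(=O)N1I
Why: Electrophilic aromatic iodination goes to the trioxygenated ring, which is far more nucleophilic than the alkyne or the other arenes, and its two free positions are interchanged by rotation about the C3–aryl bond, so one mono-iodide should form.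

Step 12
Reactants: 20 4-(2-bromoethyl)phenol
Product: 21 [4-(2-bromoethyl)phenoxy](tert-butyl)dimethylsilane
Conditions: TBSCl, imidazole, CH2Cl2, rt
Reagents that add atoms: tert-butyldimethylsilyl chloride, CC(C)(C)[Si](C)(C)Cl
Why: Imidazole-promoted O-silylation of the phenol is faster than any displacement of the primary bromide under these weakly basic conditions.

Step 13
Reactants: 19 (3R)-3-[2,6-bis(tert-butyldimethylsilyloxy)-3-iodo-4-methoxyphenyl]-5-[4-(tert-butyldimethylsilyloxy)phenyl]pent-4-ynal; 21 [4-(2-bromoethyl)phenoxy](tert-butyl)dimethylsilane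
Product: 24 (3R,5S)-3-[2,6-bis(tert-butyldimethylsilyloxy)-3-iodo-4-methoxyphenyl]-1,7-bis[4-(tert-butyldimethylsilyloxy)phenyl]hept-1-yn-5-ol, via Grignard reagent 22 (not isolated), via dialkylzinc 23 (not isolated)
Conditions: 21 (4 equiv), Mg, Et2O, rt; ZnCl2 (2 equiv), then 1,4-dioxane, filter; Ti(OiPr)4 (1.4 equiv), (R,R)-TADDOL (20 mol%), toluene, −30 °C, then 19
Reagents that add atoms: none
Why: Catalytic enantioselective dialkylzinc addition to an aldehyde (titanium TADDOLate; zinc reagent made by Grignard transmetalation and freed of magnesium salts with dioxane), in which the (R,R)-catalyst is expected to deliver the alkyl group to the Si face and so set (5S) under catalyst control, the remote C3 centre having little influence.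

Step 14
Reactants: 24 (3R,5S)-3-[2,6-bis(tert-butyldimethylsilyloxy)-3-iodo-4-methoxyphenyl]-1,7-bis[4-(tert-butyldimethylsilyloxy)phenyl]hept-1-yn-5-ol
Product: 25 (1E,3R,5S)-3-[2,6-bis(tert-butyldimethylsilyloxy)-3-iodo-4-methoxyphenyl]-1,7-bis[4-(tert-butyldimethylsilyloxy)phenyl]hept-1-en-5-ol
Conditions: [Cp*Ru(cod)Cl] (5 mol%), AgOTf (5 mol%), H2 (10 bar), CH2Cl2, rt
Reagents that add atoms: none
Why: Ruthenium-catalysed trans-hydrogenation of an internal alkyne delivers both hydrogens in an anti sense at the Cp*Ru centre and gives the E-alkene directly without fluoride, so all silyl ethers and the C3 and C5 centres should be untouched.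

Step 15
Reactants: 26 4-(tert-butyldimethylsilyloxy)benzaldehyde; 27 diethyl {2-[methoxy(methyl)amino]-2-oxoethyl}phosphonate
Product: 28 (E)-3-[4-(tert-butyldimethylsilyloxy)phenyl]-N-methoxy-N-methylprop-2-enamide
Conditions: NaH, THF, 0 °C → rt
Reagents that add atoms: none
Why: Horner–Wadsworth–Emmons olefination with the stabilised amide phosphonate gives the E-configured unsaturated Weinreb amide.

Step 16
Reactants: 25 (1E,3R,5S)-3-[2,6-bis(tert-butyldimethylsilyloxy)-3-iodo-4-methoxyphenyl]-1,7-bis[4-(tert-butyldimethylsilyloxy)phenyl]hept-1-en-5-ol; 28 (E)-3-[4-(tert-butyldimethylsilyloxy)phenyl]-N-methoxy-N-methylprop-2-enamide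
Product: 30 (E)-1-{2,4-bis(tert-butyldimethylsilyloxy)-3-[(1E,3R,5S)-5-hydroxy-1,7-bis[4-(tert-butyldimethylsilyloxy)phenyl]hept-1-en-3-yl]-6-methoxyphenyl}-3-[4-(tert-butyldimethylsilyloxy)phenyl]prop-2-en-1-one, via arylmagnesium chloride 29 (not isolated)
Conditions: iPrMgCl·LiCl (2.2 equiv), THF, −20 °C → rt; then 28 (1.5 equiv), 0 °C → rt; aq NH4Cl
Reagents that add atoms: none
Why: Iodine–magnesium exchange (the first equivalent deprotonates the alcohol) followed by Weinreb ketone synthesis, in which the chelated tetrahedral adduct stops at the ketone and an arylmagnesium, unlike an aryllithium, should not trigger O→C migration of the ortho silyl group.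

Step 17
Reactants: 30 (E)-1-{2,4-bis(tert-butyldimethylsilyloxy)-3-[(1E,3R,5S)-5-hydroxy-1,7-bis[4-(tert-butyldimethylsilyloxy)phenyl]hept-1-en-3-yl]-6-methoxyphenyl}-3-[4-(tert-butyldimethylsilyloxy)phenyl]prop-2-en-1-one
Product: 31 calyxin A, (E)-1-{2,4-dihydroxy-3-[(1E,3R,5S)-5-hydroxy-1,7-bis(4-hydroxyphenyl)hept-1-en-3-yl]-6-methoxyphenyl}-3-(4-hydroxyphenyl)prop-2-en-1-one
Conditions: TBAF (6 equiv), AcOH (6 equiv), THF, 0 °C → rt
Reagents that add atoms: none
Why: Fluoride-mediated cleavage of the five aryl silyl ethers, buffered with acetic acid so that neither base-induced flavanone closure nor acid-induced addition of the C5 hydroxyl to the hydroxystyrene should intervene.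

Compound list
1 | 5-methoxyresorcinol | COc1cc(O)cc(O)c1 | starting material
2 | 1-methoxy-3,5-bis(methoxymethoxy)benzene | COCOc1cc(OC)cc(OCOC)c1 | intermediate
3 | [4-methoxy-2,6-bis(methoxymethoxy)phenyl]lithium | [Li]c1c(OCOC)cc(OC)cc1OCOC | intermediate (not isolated)
4 | 4-methoxy-2,6-bis(methoxymethoxy)benzaldehyde | COCOc1cc(OC)cc(OCOC)c1C=O | intermediate
5 | 2,6-dihydroxy-4-methoxybenzaldehyde | COc1cc(O)c(C=O)c(O)c1 | intermediate
6 | 2,6-bis(tert-butoxycarbonyloxy)-4-methoxybenzaldehyde | COc1cc(OC(=O)OC(C)(C)C)c(C=O)c(OC(=O)OC(C)(C)C)c1 | intermediate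
7 | (1R,2S)-trans-2-phenylcyclohexanol | O[C@@H]1CCCC[C@H]1c1ccccc1 | starting material
8 | (1R,2S)-1-(ethenyloxy)-2-phenylcyclohexane | C=CO[C@@H]1CCCC[C@H]1c1ccccc1 | intermediate
9 | 4-iodophenol | Oc1ccc(I)cc1 | starting material
10 | tert-butyl(4-iodophenoxy)dimethylsilane | CC(C)(C)[Si](C)(C)Oc1ccc(I)cc1 | intermediate
11 | tert-butyl(4-ethynylphenoxy)dimethylsilane | C#Cc1ccc(O[Si](C)(C)C(C)(C)C)cc1 | intermediate
12 | lithium [4-(tert-butyldimethylsilyloxy)phenyl]acetylide | [Li]C#Cc1ccc(O[Si](C)(C)C(C)(C)C)cc1 | intermediate (not isolated)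
13 | lithium 3-(tert-butoxycarbonyloxy)-2-{1-(tert-butoxycarbonyloxy)-3-[4-(tert-butyldimethylsilyloxy)phenyl]prop-2-ynyl}-5-methoxyphenolate | [Li]Oc1cc(OC)cc(OC(=O)OC(C)(C)C)c1C(OC(=O)OC(C)(C)C)C#Cc1ccc(O[Si](C)(C)C(C)(C)C)cc1 | intermediate (not isolated)
14 | (E)-5-(tert-butoxycarbonyloxy)-6-{3-[4-(tert-butyldimethylsilyloxy)phenyl]prop-2-ynylidene}-3-methoxycyclohexa-2,4-dien-1-one | COC1=CC(=O)/C(=C/C#Cc2ccc(O[Si](C)(C)C(C)(C)C)cc2)C(OC(=O)OC(C)(C)C)=C1 | intermediate (not isolated)
15 | (2S,4R)-5-(tert-butoxycarbonyloxy)-4-{[4-(tert-butyldimethylsilyloxy)phenyl]ethynyl}-7-methoxy-2-{[(1R,2S)-2-phenylcyclohexyl]oxy}chroman | COc1cc(OC(=O)OC(C)(C)C)c2c(c1)O[C@H](O[C@@H]1CCCC[C@H]1c1ccccc1)C[C@@H]2C#Cc1ccc(O[Si](C)(C)C(C)(C)C)cc1 | intermediate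
16 | (2S,4R)-4-{[4-(tert-butyldimethylsilyloxy)phenyl]ethynyl}-7-methoxy-2-{[(1R,2S)-2-phenylcyclohexyl]oxy}chroman-5-ol | COc1cc(O)c2c(c1)O[C@H](O[C@@H]1CCCC[C@H]1c1ccccc1)C[C@@H]2C#Cc1ccc(O[Si](C)(C)C(C)(C)C)cc1 | intermediate (not isolated)
17 | (4R)-4-{[4-(tert-butyldimethylsilyloxy)phenyl]ethynyl}-7-methoxychroman-2,5-diol | COc1cc(O)c2c(c1)OC(O)C[C@@H]2C#Cc1ccc(O[Si](C)(C)C(C)(C)C)cc1 | intermediate
18 | (3R)-3-[2,6-bis(tert-butyldimethylsilyloxy)-4-methoxyphenyl]-5-[4-(tert-butyldimethylsilyloxy)phenyl]pent-4-ynal | COc1cc(O[Si](C)(C)C(C)(C)C)c([C@H](CC=O)C#Cc2ccc(O[Si](C)(C)C(C)(C)C)cc2)c(O[Si](C)(C)C(C)(C)C)c1 | intermediate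
19 | (3R)-3-[2,6-bis(tert-butyldimethylsilyloxy)-3-iodo-4-methoxyphenyl]-5-[4-(tert-butyldimethylsilyloxy)phenyl]pent-4-ynal | COc1cc(O[Si](C)(C)C(C)(C)C)c([C@H](CC=O)C#Cc2ccc(O[Si](C)(C)C(C)(C)C)cc2)c(O[Si](C)(C)C(C)(C)C)c1I | intermediate
20 | 4-(2-bromoethyl)phenol | Oc1ccc(CCBr)cc1 | starting material
21 | [4-(2-bromoethyl)phenoxy](tert-butyl)dimethylsilane | CC(C)(C)[Si](C)(C)Oc1ccc(CCBr)cc1 | intermediate
22 | {2-[4-(tert-butyldimethylsilyloxy)phenyl]ethyl}magnesium bromide | CC(C)(C)[Si](C)(C)Oc1ccc(CC[Mg]Br)cc1 | intermediate (not isolated)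
23 | bis{2-[4-(tert-butyldimethylsilyloxy)phenyl]ethyl}zinc | CC(C)(C)[Si](C)(C)Oc1ccc(CC[Zn]CCc2ccc(O[Si](C)(C)C(C)(C)C)cc2)cc1 | intermediate (not isolated)
24 | (3R,5S)-3-[2,6-bis(tert-butyldimethylsilyloxy)-3-iodo-4-methoxyphenyl]-1,7-bis[4-(tert-butyldimethylsilyloxy)phenyl]hept-1-yn-5-ol | COc1cc(O[Si](C)(C)C(C)(C)C)c([C@H](C[C@@H](O)CCc2ccc(O[Si](C)(C)C(C)(C)C)cc2)C#Cc2ccc(O[Si](C)(C)C(C)(C)C)cc2)c(O[Si](C)(C)C(C)(C)C)c1I | intermediate
25 | (1E,3R,5S)-3-[2,6-bis(tert-butyldimethylsilyloxy)-3-iodo-4-methoxyphenyl]-1,7-bis[4-(tert-butyldimethylsilyloxy)phenyl]hept-1-en-5-ol | COc1cc(O[Si](C)(C)C(C)(C)C)c([C@@H](/C=C/c2ccc(O[Si](C)(C)C(C)(C)C)cc2)C[C@@H](O)CCc2ccc(O[Si](C)(C)C(C)(C)C)cc2)c(O[Si](C)(C)C(C)(C)C)c1I | intermediate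
26 | 4-(tert-butyldimethylsilyloxy)benzaldehyde | CC(C)(C)[Si](C)(C)Oc1ccc(C=O)cc1 | starting material
27 | diethyl {2-[methoxy(methyl)amino]-2-oxoethyl}phosphonate | CCOP(=O)(CC(=O)N(C)OC)OCC | starting material
28 | (E)-3-[4-(tert-butyldimethylsilyloxy)phenyl]-N-methoxy-N-methylprop-2-enamide | CON(C)C(=O)/C=C/c1ccc(O[Si](C)(C)C(C)(C)C)cc1 | intermediate
29 | chloromagnesium alkoxide arylmagnesium chloride derived from 25 (Mg in place of I, O–MgCl at C5) | COc1cc(O[Si](C)(C)C(C)(C)C)c([C@@H](/C=C/c2ccc(O[Si](C)(C)C(C)(C)C)cc2)C[C@@H](O[Mg]Cl)CCc2ccc(O[Si](C)(C)C(C)(C)C)cc2)c(O[Si](C)(C)C(C)(C)C)c1[Mg]Cl | intermediate (not isolated)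
30 | (E)-1-{2,4-bis(tert-butyldimethylsilyloxy)-3-[(1E,3R,5S)-5-hydroxy-1,7-bis[4-(tert-butyldimethylsilyloxy)phenyl]hept-1-en-3-yl]-6-methoxyphenyl}-3-[4-(tert-butyldimethylsilyloxy)phenyl]prop-2-en-1-one | COc1cc(O[Si](C)(C)C(C)(C)C)c([C@@H](/C=C/c2ccc(O[Si](C)(C)C(C)(C)C)cc2)C[C@@H](O)CCc2ccc(O[Si](C)(C)C(C)(C)C)cc2)c(O[Si](C)(C)C(C)(C)C)c1C(=O)/C=C/c1ccc(O[Si](C)(C)C(C)(C)C)cc1 | intermediate
31 | calyxin A | COc1cc(O)c([C@@H](/C=C/c2ccc(O)cc2)C[C@@H](O)CCc2ccc(O)cc2)c(O)c1C(=O)/C=C/c1ccc(O)cc1 | target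

Total step count: 17. Longest linear sequence: 12 steps (1, 2, 3, 4, 8, 9, 10, 11, 13, 14, 16, 17).

Steps most likely to fail

Step 8. The methide may be consumed before cycloaddition, by addition of tert-butoxide or a second acetylide at the methide carbon or the alkyne terminus, or by self-condensation. Facial and endo/exo selectivity may also erode, because a slim alkynyl group next to an ortho carbonate fixes the methide geometry less firmly than an alkyl or aryl group. The fallback leaves the cycloaddition and sets C3 by catalytic asymmetric conjugate alkynylation; it sets out from 5 and returns at 18, bypassing steps 8–10. Both phenols of 5 are silylated (TBSCl, imidazole) to give 2,6-bis(tert-butyldimethylsilyloxy)-4-methoxybenzaldehyde F1. Knoevenagel condensation with Meldrum's acid (piperidine/AcOH cat.) gives the arylidene Meldrum's acid F2. Copper-catalysed enantioselective conjugate addition of alkyne 11 (Cu(OAc)2, sodium ascorbate, PINAP ligand, water; ligand antipode chosen for (R)) gives the alkynylated Meldrum's acid F3. Methanolysis with decarboxylation (MeOH, pyridine, heat) gives the methyl ester F4, and DIBAL-H at −78 °C gives aldehyde 18.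

Step 14. Hydrogen delivery may run partly through geminal addition and a ruthenium carbene, which leads to over-reduction or to migration of the double bond towards C3 with loss of that stereocentre. Turnover on a hindered aryl alkyne may be slow, and hydrogenolysis of the carbon–iodine bond cannot be excluded. The fallback replaces direct hydrogenation by hydrometalation and protodemetalation; it sets out from 24 and returns at 25. trans-Hydrosilylation ([Cp*Ru(MeCN)3]PF6, (EtO)3SiH, CH2Cl2, 0 °C → rt) gives the (Z)-alkenylsilane F5, drawn with silicon on C1; the C2 regioisomer converges on the same alkene. Protodesilylation with TBAF/CuI in THF, which also strips the four aryl silyl ethers, gives the (E)-alkene tetraphenol F6. Re-silylation of the four phenols (TBSCl 4.2 equiv, imidazole, DMF, 0 °C) returns 25.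

Step 10. Silylation may take place at the hemiacetal oxygen of the closed form, which would leave C5 masked as a silyl lactol ether instead of freeing the aldehyde. The fallback opens the ring by reduction and restores the aldehyde by oxidation; it sets out from 17 and returns at 18. NaBH4 in MeOH reduces the lactol to the ring-opened triol F7. Exhaustive silylation (TBSCl, imidazole, DMF) gives the fully silylated ether F8. Selective cleavage of the primary alkyl silyl ether (PPTS, EtOH), to which aryl silyl ethers are inert, gives the primary alcohol F9, and Dess–Martin periodinane oxidation gives 18.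

Further compounds
F1 | step 8 | 2,6-bis(tert-butyldimethylsilyloxy)-4-methoxybenzaldehyde | COc1cc(O[Si](C)(C)C(C)(C)C)c(C=O)c(O[Si](C)(C)C(C)(C)C)c1
F2 | step 8 | 5-[2,6-bis(tert-butyldimethylsilyloxy)-4-methoxybenzylidene]-2,2-dimethyl-1,3-dioxane-4,6-dione | COc1cc(O[Si](C)(C)C(C)(C)C)c(C=C2C(=O)OC(C)(C)OC2=O)c(O[Si](C)(C)C(C)(C)C)c1
F3 | step 8 | 5-{(1R)-1-[2,6-bis(tert-butyldimethylsilyloxy)-4-methoxyphenyl]-3-[4-(tert-butyldimethylsilyloxy)phenyl]prop-2-yn-1-yl}-2,2-dimethyl-1,3-dioxane-4,6-dione | COc1cc(O[Si](C)(C)C(C)(C)C)c([C@H](C2C(=O)OC(C)(C)OC2=O)C#Cc2ccc(O[Si](C)(C)C(C)(C)C)cc2)c(O[Si](C)(C)C(C)(C)C)c1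
F4 | step 8 | methyl (3R)-3-[2,6-bis(tert-butyldimethylsilyloxy)-4-methoxyphenyl]-5-[4-(tert-butyldimethylsilyloxy)phenyl]pent-4-ynoate | COc1cc(O[Si](C)(C)C(C)(C)C)c([C@H](CC(=O)OC)C#Cc2ccc(O[Si](C)(C)C(C)(C)C)cc2)c(O[Si](C)(C)C(C)(C)C)c1
F5 | step 14 | (1Z,3R,5S)-3-[2,6-bis(tert-butyldimethylsilyloxy)-3-iodo-4-methoxyphenyl]-1,7-bis[4-(tert-butyldimethylsilyloxy)phenyl]-1-(triethoxysilyl)hept-1-en-5-ol | COc1cc(O[Si](C)(C)C(C)(C)C)c([C@@H](/C=C(/c2ccc(O[Si](C)(C)C(C)(C)C)cc2)[Si](OCC)(OCC)OCC)C[C@@H](O)CCc2ccc(O[Si](C)(C)C(C)(C)C)cc2)c(O[Si](C)(C)C(C)(C)C)c1I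
F6 | step 14 | 2-[(1E,3R,5S)-5-hydroxy-1,7-bis(4-hydroxyphenyl)hept-1-en-3-yl]-4-iodo-5-methoxybenzene-1,3-diol | COc1cc(O)c([C@@H](/C=C/c2ccc(O)cc2)C[C@@H](O)CCc2ccc(O)cc2)c(O)c1I
F7 | step 10 | 2-{(3R)-5-hydroxy-1-[4-(tert-butyldimethylsilyloxy)phenyl]pent-1-yn-3-yl}-5-methoxybenzene-1,3-diol | COc1cc(O)c([C@H](CCO)C#Cc2ccc(O[Si](C)(C)C(C)(C)C)cc2)c(O)c1
F8 | step 10 | (3R)-3-[2,6-bis(tert-butyldimethylsilyloxy)-4-methoxyphenyl]-1-(tert-butyldimethylsilyloxy)-5-[4-(tert-butyldimethylsilyloxy)phenyl]pent-4-yne | COc1cc(O[Si](C)(C)C(C)(C)C)c([C@H](CCO[Si](C)(C)C(C)(C)C)C#Cc2ccc(O[Si](C)(C)C(C)(C)C)cc2)c(O[Si](C)(C)C(C)(C)C)c1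
F9 | step 10 | (3R)-3-[2,6-bis(tert-butyldimethylsilyloxy)-4-methoxyphenyl]-5-[4-(tert-butyldimethylsilyloxy)phenyl]pent-4-yn-1-ol | COc1cc(O[Si](C)(C)C(C)(C)C)c([C@H](CCO)C#Cc2ccc(O[Si](C)(C)C(C)(C)C)cc2)c(O[Si](C)(C)C(C)(C)C)c1
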